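**Strategy.** The cyclohexene ring (C1, C10, C11, C12, C13, C14; briarane numbering) carries a tertiary carbinol C11(OH)(CH3) next to oxygenated C12, the signature of an α-ketol rearrangement. The ring is therefore carried as a cyclopentene (C1, C10, C12, C13, C14) whose C12 bears OH and an acetyl group (future C11 and its methyl), assembled by aldol union of a cyclopentenone with a C7–C9/C17–C19 aldehyde. Base-induced 1,2-shift of C10 from C12 to the acetyl carbon expands the ring to the six-membered enone and sets C11 in one operation. CBS reduction, Nozaki–Hiyama–Kishi closure of the ten-membered ring at C6–C7 and lactonisation complete the route.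

Key step: step 19

Remark: briarane numbering (C1–C20) is used for all intermediates; where a catalyst enantiomer is named, it is the one expected from the accepted stereochemical models for the drawn configuration.

**Fragment A (steps 1–9)**

Step 1
Reactants: 1 prop-2-yn-1-ol
Product: 3 (Z)-3-iodo-2-methylprop-2-en-1-ol, via alkenylmagnesium alkoxide 2 (not isolated)
Conditions: MeMgBr (2.5 equiv), CuI (10 mol %), THF, −10 → 20 °C; then I2, −30 → 0 °C; aq NH4Cl
Reagents that add atoms: methylmagnesium bromide C[Mg]Br; iodine II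
Why: Cu-catalysed anti-carbomagnesiation of the propargylic magnesium alkoxide places Mg cis to CH2O in a five-membered chelate, so iodinolysis should give the Z iodoalkene (I cis to the future C4).

Step 2
Reactants: 3 (Z)-3-iodo-2-methylprop-2-en-1-ol
Product: 4 (Z)-3-bromo-1-iodo-2-methylprop-1-ene
Conditions: CBr4, PPh3, CH2Cl2, 0 °C
Reagents that add atoms: carbon tetrabromide BrC(Br)(Br)Br
Why: Appel bromination of the primary allylic alcohol, which should leave the alkene geometry untouched.

Step 3
Reactants: 5 ethynyltrimethylsilane; 4 (Z)-3-bromo-1-iodo-2-methylprop-1-ene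
Product: 7 (Z)-(5-iodo-4-methylpent-4-en-1-yn-1-yl)trimethylsilane, via [(trimethylsilyl)ethynyl]magnesium bromide 6 (not isolated)
Conditions: EtMgBr, THF, 0 → 20 °C; then CuBr·SMe2 (5 mol %), 4, 20 → 45 °C
Reagents that add atoms: none
Why: Cu-catalysed coupling of an alkynyl Grignard reagent with an allylic bromide at its primary terminus should give the skipped enyne with the vinyl iodide intact.

Step 4
Reactants: 7 silyl enyne; 8 3-methylcyclopent-2-en-1-one
Product: 10 (S)-3-[(1Z,4Z)-5-iodo-4-methyl-1-(trimethylsilyl)penta-1,4-dien-1-yl]-3-methylcyclopentan-1-one, via alkenylalane 9 (not isolated)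
Conditions: DIBAL-H, hexanes/THF, 55 °C; then 8, chiral sulfonate-bearing NHC–Ag complex (2.5 mol %), Cu(OTf)2 (5 mol %), THF, −78 → −30 °C; aq Rochelle salt
Reagents that add atoms: none
Why: cis-hydroalumination puts Al on the silyl-bearing alkyne carbon, and NHC–Cu-catalysed asymmetric conjugate addition of this Si-substituted alkenylaluminium to the β-methyl enone should create the C1 quaternary centre under catalyst control (NHC enantiomer chosen for the S ketone).

Step 5
Reactants: 10 cyclopentanone
Product: 11 (R)-4-[(1Z,4Z)-5-iodo-4-methyl-1-(trimethylsilyl)penta-1,4-dien-1-yl]-4-methylcyclopent-2-en-1-one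
Conditions: IBX, DMSO/PhF, 70 °C
Reagents that add atoms: none
Why: IBX dehydrogenation of the ketone can only introduce C13=C14, because the other α-carbon (C10) is flanked by quaternary C1.

Step 6
Reactants: 11 enone
Product: 13 (R)-4-[(Z)-5-iodo-4-methylpent-4-enoyl]-4-methylcyclopent-2-en-1-one, via epoxysilane 12 (not isolated)
Conditions: m-CPBA, CH2Cl2, 0 °C; then 10 % aq H2SO4, THF, 20 °C
Reagents that add atoms: m-chloroperbenzoic acid O=C(OO)c1cccc(Cl)c1
Why: the electron-rich vinylsilane should be epoxidised in preference to the enone and the iodoalkene, and acid opening of the α,β-epoxysilane followed by Peterson-type loss of silanol gives the ketone at the silicon-bearing carbon (C2).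

Step 7
Reactants: 13 enedione
Product: 14 (1R,4R)-4-[(1R,4Z)-1-hydroxy-5-iodo-4-methylpent-4-en-1-yl]-4-methylcyclopent-2-en-1-ol
Conditions: (S)-2-methyl-CBS-oxazaborolidine (0.5 equiv), catecholborane, toluene, −78 → −30 °C
Reagents that add atoms: none
Why: CBS reduction with quaternary C1 as the large and C3H2 as the small substituent should set C2 by reagent control; the ring carbonyl is reduced at the same time and its configuration is of no consequence.

Step 8
Reactants: 14 diol
Product: 15 (R)-4-[(1R,4Z)-1-hydroxy-5-iodo-4-methylpent-4-en-1-yl]-4-methylcyclopent-2-en-1-one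
Conditions: MnO2, CH2Cl2, 20 °C
Reagents that add atoms: none
Why: MnO2 oxidises the allylic ring alcohol selectively and leaves the saturated neopentyl C2 carbinol.

Step 9
Reactants: 15 hydroxy enone
Product: 16 (R)-4-[(1R,4Z)-5-iodo-4-methyl-1-(triethylsilyloxy)pent-4-en-1-yl]-4-methylcyclopent-2-en-1-one
Conditions: TESOTf, 2,6-lutidine, CH2Cl2, −78 °C
Reagents that add atoms: triethylsilyl trifluoromethanesulfonate CC[Si](CC)(CC)OS(=O)(=O)C(F)(F)F
Why: silylation of the hindered secondary alcohol with a silyl triflate gives a bulky, non-coordinating group on the C2 chain.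

**Fragment B (steps 10–16)**

Step 10
Reactants: 17 methyl 2-(hydroxymethyl)prop-2-enoate
Product: 18 methyl 2-{[(tert-butyldiphenylsilyl)oxy]methyl}prop-2-enoate
Conditions: TBDPSCl, imidazole, DMF, 20 °C
Reagents that add atoms: tert-butyl(chloro)diphenylsilane CC(C)(C)[Si](Cl)(c1ccccc1)c1ccccc1
Why: standard silylation of a primary alcohol; this oxygen becomes O7 and must outlast the TES groups.

Step 11
Reactants: 18 silyloxymethyl acrylate
Product: 20 methyl 3-[(tert-butyldiphenylsilyl)oxy]-2-oxopropanoate, via ozonide 19 (not isolated)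
Conditions: O3, CH2Cl2, −78 °C; then Me2S, −78 → 20 °C
Reagents that add atoms: ozone [O-][O+]=O
Why: ozonolysis of the 1,1-disubstituted alkene with reductive work-up should give the α-keto ester.

Step 12
Reactants: 21 S-ethyl propanethioate
Product: 23 (Z)-{[1-(ethylsulfanyl)prop-1-en-1-yl]oxy}trimethylsilane, via lithium thioester enolate 22 (not isolated)
Conditions: LDA, THF, −78 °C; then TMSCl
Reagents that add atoms: chlorotrimethylsilane C[Si](C)(C)Cl
Why: kinetic enolisation of the thioester and O-silylation give the silyl ketene thioacetal needed for a Mukaiyama aldol.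

Step 13
Reactants: 20 α-keto ester; 23 silyl ketene thioacetal
Product: 25 S-ethyl (2R,3S)-3-hydroxy-4-methoxy-2-methyl-4-oxo-3-{[(tert-butyldiphenylsilyl)oxy]methyl}butanethioate, via trimethylsilyl ether 24 (not isolated)
Conditions: [Cu((R,R)-t-Bu-box)](OTf)2 (10 mol %), THF, −78 °C; then 1 M HCl
Reagents that add atoms: none
Why: enantioselective Mukaiyama aldol to an α-keto ester held as a five-membered chelate on the Cu(II)–bis(oxazoline) Lewis acid; the ligand enantiomer should set the C8 carbinol and the open transition state the syn relationship to C17.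

Step 14
Reactants: 25 hydroxy thioester
Product: 26 triethylsilyl ether of 25
Conditions: TESOTf, 2,6-lutidine, CH2Cl2, 0 → 20 °C
Reagents that add atoms: triethylsilyl trifluoromethanesulfonate CC[Si](CC)(CC)OS(=O)(=O)C(F)(F)F
Why: silyl triflate protection of the tertiary alcohol blocks retro-aldol and β-lactone formation in the following steps.

Step 15
Reactants: 26 silylated thioester
Product: 27 1-tert-butyl 4-methyl (2R,3S)-2-methyl-3-(triethylsilyloxy)-3-{[(tert-butyldiphenylsilyl)oxy]methyl}butanedioate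
Conditions: AgOCOCF3, t-BuOH, Na2HPO4, CH2Cl2, 20 °C
Reagents that add atoms: tert-butanol CC(C)(C)O
Why: thiophilic Ag(I) activation of the thioester and acyl transfer to tert-butanol should give an ester (C19) that resists DIBAL-H and organometallic reagents.

Step 16
Reactants: 27 diester
Product: 28 tert-butyl (2R,3S)-4-[(tert-butyldiphenylsilyl)oxy]-3-formyl-2-methyl-3-(triethylsilyloxy)butanoate
Conditions: DIBAL-H, CH2Cl2, −78 °C; MeOH, aq Rochelle salt
Reagents that add atoms: none
Why: partial reduction of the α-silyloxy methyl ester stops at the aldehyde (C9) through a stable tetrahedral aluminate, while the tert-butyl ester is not attacked at −78 °C.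

**Union, ring expansion and end game (steps 17–26)**

Step 17
Reactants: 16 cyclopentenone; 28 aldehyde
Product: 31 tris-TES aldol adduct (C9–C10 bond formed), via lithium dienolate 29 (not isolated), via lithium aldolate 30 (not isolated)
Conditions: LDA, THF, −78 °C; 28, −78 °C; then TESOTf, −78 → −40 °C
Reagents that add atoms: triethylsilyl trifluoromethanesulfonate CC[Si](CC)(CC)OS(=O)(=O)C(F)(F)F
Why: LDA can form only the α′ cross-conjugated enolate, which should add anti to the branched C2 chain on C1 (C9 chain cis to CH3-15) through a Zimmerman–Traxler chair of the ring-locked (E)-enolate that gives the anti aldol and with it the C9 carbinol, against only a weak intrinsic facial bias of the fully α-substituted aldehyde; in situ silylation blocks retro-aldol cleavage.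

Step 18
Reactants: 31 aldol adduct; 32 ethyl vinyl ether
Product: 35 α-ketol (1-acetylcyclopent-2-en-1-ol), via 1-ethoxyvinyllithium 33 (not isolated), via enol ether carbinol 34 (not isolated)
Conditions: 32 (excess), t-BuLi, THF, −78 → 0 °C; CeCl3, −78 °C; 31; then 0.5 M HCl/THF, 0 °C
Reagents that add atoms: water O
Why: the cerium-modified acyl-anion equivalent should add 1,2 to the C12 carbonyl from the α face, anti to the C9 chain on C10 (OH β, future acetyl α), without enolisation or iodine–metal exchange, and mild acid hydrolysis of the enol ether unveils the methyl ketone.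

Step 19
Reactants: 35 α-ketol
Product: 37 ring-expanded 11-O-TES cyclohex-2-enone, via ring-expanded potassium alkoxide 36 (not isolated)
Conditions: KHMDS (1.05 equiv), 18-crown-6, THF, −78 → 0 °C; then TESCl
Reagents that add atoms: chlorotriethylsilane CC[Si](Cl)(CC)CC
Why: KHMDS deprotonates the tertiary C12 hydroxyl and the C10–C12 σ-bond migrates with its electron pair onto the adjacent acetyl carbonyl carbon (the future C11) while C12 collapses to the ketone, an anionic α-ketol (acyloin) rearrangement whose product alkoxide 36 is capped as the TES ether. The closest known reaction type is the base-mediated ring enlargement of 1-acylcycloalkanols to 2-hydroxy-2-methylcycloalkanones, as in the D-homoannulation of 17-hydroxy-20-keto steroids. The six-membered ring C1–C10–C11–C12–C13–C14 is not closed by a new ring-forming attack but grows out of the cyclopentene by a suprafacial 1,2-shift through a three-centre bridged transition state that inserts C11 between C10 and C12, with retention at the migrating C10. C11 is the only new stereocentre and is controlled by the C12 configuration from step 18 (acetyl on the α face) together with the transoid, dipole-minimised arrangement of C–O⁻ and C=O expected for the crown-ether-separated, non-chelating potassium alkoxide, so that C10 adds to the carbonyl face that leaves the new oxygen α (cis to H-10) and the methyl β. The step needs migration of sp3 C10 and not of vinylic C13; this should be secured because the shift is reversible and only C10 migration leads to the conjugated, strain-relieved cyclohex-2-enone as thermodynamic sink, and because the weaker, more substituted sp3–sp3 bond is the one that breaks.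

Step 20
Reactants: 37 enone
Product: 38 12α-allylic alcohol
Conditions: (S)-2-methyl-CBS-oxazaborolidine (0.5 equiv), catecholborane, toluene, −78 → −40 °C
Reagents that add atoms: none
Why: CBS 1,2-reduction with the fully substituted C11 as the large and vinylic C13 as the small substituent should deliver hydride to the β face and give the 12α-carbinol cis to O11, overriding the substrate preference for axial attack.

Step 21
Reactants: 38 tetrakis-TES ether
Product: 39 pentaol (free OH at C2, C8, C9, C11, C12)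
Conditions: HF·pyridine, pyridine, THF, 0 °C
Reagents that add atoms: none
Why: buffered HF·pyridine cleaves the four TES ethers much faster than the primary TBDPS ether and does not affect the tert-butyl ester.

Step 22
Reactants: 39 pentaol
Product: 40 2,9,12-triacetate
Conditions: Ac2O, pyridine, DMAP (cat.), CH2Cl2, 0 → 20 °C
Reagents that add atoms: acetic anhydride CC(=O)OC(C)=O
Why: the three secondary hydroxyls are acylated while the tertiary C8 and C11 hydroxyls should remain free under these mild conditions.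

Step 23
Reactants: 40 triacetate
Product: 41 primary alcohol (C7–OH)
Conditions: HF·pyridine, THF, 20 → 40 °C
Reagents that add atoms: none
Why: acidic fluoride removes the TBDPS group without acetyl migration or ester cleavage.

Step 24
Reactants: 41 primary alcohol
Product: 42 α-hydroxy aldehyde (C7=O)
Conditions: Dess–Martin periodinane, NaHCO3, CH2Cl2, 0 → 20 °C
Reagents that add atoms: none
Why: Dess–Martin oxidation converts the only primary or secondary free hydroxyl into the aldehyde; the tertiary alcohols are inert.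

Step 25
Reactants: 42 iodo aldehyde
Product: 43 ten-membered carbocycle (7-carbinol)
Conditions: CrCl2 (10 equiv), NiCl2 (1 mol %), DMSO, 0.003 M, 20 °C
Reagents that add atoms: none
Why: Nozaki–Hiyama–Kishi reaction (Ni-catalysed formation of the alkenylchromium(III) species with retention of the Z geometry, then addition to the aldehyde) should close the ring at C6–C7 in the presence of acetates, ester and free tertiary alcohols, the α-alkoxide-chelated aldehyde being attacked on the face that carries C9, through which the nucleophile is tethered.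

Step 26
Reactants: 43 hydroxy tert-butyl ester
Product: 44 CNP0129620.2 (target)
Conditions: TFA/CH2Cl2 (1:5), 0 → 20 °C
Reagents that add atoms: none
Why: acidolysis of the tert-butyl ester is followed by spontaneous γ-lactonisation of the C19 acid onto the C7 hydroxyl with retention at C7, C9 being blocked as its acetate.

**Compound list**

1 | prop-2-yn-1-ol | C#CCO | starting material
2 | bromomagnesium (Z)-3-(bromomagnesio)-2-methylprop-2-en-1-olate | Br[Mg]OC/C(C)=C\[Mg]Br | intermediate
3 | (Z)-3-iodo-2-methylprop-2-en-1-ol | OC/C(C)=C\I | intermediate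
4 | (Z)-3-bromo-1-iodo-2-methylprop-1-ene | BrC/C(C)=C\I | intermediate
5 | ethynyltrimethylsilane | C[Si](C)(C)C#C | starting material
6 | [(trimethylsilyl)ethynyl]magnesium bromide | C[Si](C)(C)C#C[Mg]Br | intermediate
7 | (Z)-(5-iodo-4-methylpent-4-en-1-yn-1-yl)trimethylsilane | C[Si](C)(C)C#CC/C(C)=C\I | intermediate
8 | 3-methylcyclopent-2-en-1-one | CC1=CC(=O)CC1 | starting material
9 | diisobutyl[(1Z,4Z)-5-iodo-4-methyl-1-(trimethylsilyl)penta-1,4-dien-1-yl]alane | CC(C)C[Al](CC(C)C)/C(=C/CC(/C)=C\I)[Si](C)(C)C | intermediate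
10 | (S)-3-[(1Z,4Z)-5-iodo-4-methyl-1-(trimethylsilyl)penta-1,4-dien-1-yl]-3-methylcyclopentan-1-one | O=C1CC[C@@](C)(C1)/C(=C/CC(/C)=C\I)[Si](C)(C)C | intermediate
11 | (R)-4-[(1Z,4Z)-5-iodo-4-methyl-1-(trimethylsilyl)penta-1,4-dien-1-yl]-4-methylcyclopent-2-en-1-one | O=C1C=C[C@@](C)(C1)/C(=C/CC(/C)=C\I)[Si](C)(C)C | intermediate
12 | (4R)-4-{3-[(Z)-3-iodo-2-methylprop-2-en-1-yl]-2-(trimethylsilyl)oxiran-2-yl}-4-methylcyclopent-2-en-1-one (epoxide diastereomers) | O=C1C=C[C@@](C)(C1)C2(OC2CC(/C)=C\I)[Si](C)(C)C | intermediate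
13 | (R)-4-[(Z)-5-iodo-4-methylpent-4-enoyl]-4-methylcyclopent-2-en-1-one | O=C1C=C[C@@](C)(C1)C(=O)CC/C(C)=C\I | intermediate
14 | (1R,4R)-4-[(1R,4Z)-1-hydroxy-5-iodo-4-methylpent-4-en-1-yl]-4-methylcyclopent-2-en-1-ol | O[C@H]1C=C[C@@](C)(C1)[C@H](O)CC/C(C)=C\I | intermediate
15 | (R)-4-[(1R,4Z)-1-hydroxy-5-iodo-4-methylpent-4-en-1-yl]-4-methylcyclopent-2-en-1-one | O=C1C=C[C@@](C)(C1)[C@H](O)CC/C(C)=C\I | intermediate
16 | (R)-4-[(1R,4Z)-5-iodo-4-methyl-1-(triethylsilyloxy)pent-4-en-1-yl]-4-methylcyclopent-2-en-1-one | O=C1C=C[C@@](C)(C1)[C@H](O[Si](CC)(CC)CC)CC/C(C)=C\I | intermediate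
17 | methyl 2-(hydroxymethyl)prop-2-enoate | C=C(CO)C(=O)OC | starting material
18 | methyl 2-{[(tert-butyldiphenylsilyl)oxy]methyl}prop-2-enoate | C=C(CO[Si](c1ccccc1)(c1ccccc1)C(C)(C)C)C(=O)OC | intermediate
19 | methyl 3-{[(tert-butyldiphenylsilyl)oxy]methyl}-1,2,4-trioxolane-3-carboxylate (ozonide) | COC(=O)C1(CO[Si](c2ccccc2)(c2ccccc2)C(C)(C)C)OCOO1 | intermediate
20 | methyl 3-[(tert-butyldiphenylsilyl)oxy]-2-oxopropanoate | COC(=O)C(=O)CO[Si](c1ccccc1)(c1ccccc1)C(C)(C)C | intermediate
21 | S-ethyl propanethioate | CCC(=O)SCC | starting material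
22 | lithium (Z)-1-(ethylsulfanyl)prop-1-en-1-olate | C/C=C(/O[Li])SCC | intermediate
23 | (Z)-{[1-(ethylsulfanyl)prop-1-en-1-yl]oxy}trimethylsilane | C/C=C(/O[Si](C)(C)C)SCC | intermediate
24 | trimethylsilyl ether of 25 | CCSC(=O)[C@H](C)[C@](O[Si](C)(C)C)(CO[Si](c1ccccc1)(c1ccccc1)C(C)(C)C)C(=O)OC | intermediate
25 | S-ethyl (2R,3S)-3-hydroxy-4-methoxy-2-methyl-4-oxo-3-{[(tert-butyldiphenylsilyl)oxy]methyl}butanethioate | CCSC(=O)[C@H](C)[C@](O)(CO[Si](c1ccccc1)(c1ccccc1)C(C)(C)C)C(=O)OC | intermediate
26 | S-ethyl (2R,3S)-4-methoxy-2-methyl-4-oxo-3-(triethylsilyloxy)-3-{[(tert-butyldiphenylsilyl)oxy]methyl}butanethioate | CCSC(=O)[C@H](C)[C@](O[Si](CC)(CC)CC)(CO[Si](c1ccccc1)(c1ccccc1)C(C)(C)C)C(=O)OC | intermediate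
27 | 1-tert-butyl 4-methyl (2R,3S)-2-methyl-3-(triethylsilyloxy)-3-{[(tert-butyldiphenylsilyl)oxy]methyl}butanedioate | CC(C)(C)OC(=O)[C@H](C)[C@](O[Si](CC)(CC)CC)(CO[Si](c1ccccc1)(c1ccccc1)C(C)(C)C)C(=O)OC | intermediate
28 | tert-butyl (2R,3S)-4-[(tert-butyldiphenylsilyl)oxy]-3-formyl-2-methyl-3-(triethylsilyloxy)butanoate | CC(C)(C)OC(=O)[C@H](C)[C@](O[Si](CC)(CC)CC)(CO[Si](c1ccccc1)(c1ccccc1)C(C)(C)C)C=O | intermediate
29 | lithium cross-conjugated dienolate of 16 (C12–O–Li, C10=C12) | [Li]OC1=C[C@](C)(C=C1)[C@H](O[Si](CC)(CC)CC)CC/C(C)=C\I | intermediate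
30 | lithium C9-aldolate of 16 and 28 (anti aldol, C9 chain cis to CH3-15) | [Li]O[C@H]([C@H]1C(=O)C=C[C@]1(C)[C@H](O[Si](CC)(CC)CC)CC/C(C)=C\I)[C@@](O[Si](CC)(CC)CC)(CO[Si](c1ccccc1)(c1ccccc1)C(C)(C)C)[C@@H](C)C(=O)OC(C)(C)C | intermediate
31 | tris-TES aldol adduct: cyclopent-2-enone bearing at C10 the chain CH(OTES)–C(OTES)(CH2OTBDPS)–CH(CH3)–CO2t-Bu and at C1 methyl and the (1R,4Z)-5-iodo-4-methyl-1-(triethylsilyloxy)pent-4-enyl group; C1, C2, C8, C9, C10, C17 as in the target | CC[Si](CC)(CC)O[C@H]([C@H]1C(=O)C=C[C@]1(C)[C@H](O[Si](CC)(CC)CC)CC/C(C)=C\I)[C@@](O[Si](CC)(CC)CC)(CO[Si](c1ccccc1)(c1ccccc1)C(C)(C)C)[C@@H](C)C(=O)OC(C)(C)C | intermediate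
32 | ethyl vinyl ether | C=COCC | starting material
33 | 1-ethoxyvinyllithium | [Li]C(=C)OCC | intermediate
34 | 12β-hydroxy-12α-(1-ethoxyvinyl) carbinol from 31 | CC[Si](CC)(CC)O[C@H]([C@H]1[C@](O)(C(=C)OCC)C=C[C@]1(C)[C@H](O[Si](CC)(CC)CC)CC/C(C)=C\I)[C@@](O[Si](CC)(CC)CC)(CO[Si](c1ccccc1)(c1ccccc1)C(C)(C)C)[C@@H](C)C(=O)OC(C)(C)C | intermediate
35 | α-ketol: 1-acetylcyclopent-2-en-1-ol with 12-OH β (cis to the C9 chain) and acetyl α | CC[Si](CC)(CC)O[C@H]([C@H]1[C@](O)(C(C)=O)C=C[C@]1(C)[C@H](O[Si](CC)(CC)CC)CC/C(C)=C\I)[C@@](O[Si](CC)(CC)CC)(CO[Si](c1ccccc1)(c1ccccc1)C(C)(C)C)[C@@H](C)C(=O)OC(C)(C)C | intermediate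
36 | potassium alkoxide of the ring-expanded 6-hydroxy-6-methylcyclohex-2-enone (11α-O⁻, 11β-CH3) | CC[Si](CC)(CC)O[C@H]([C@H]1[C@](C)([O-])C(=O)C=C[C@]1(C)[C@H](O[Si](CC)(CC)CC)CC/C(C)=C\I)[C@@](O[Si](CC)(CC)CC)(CO[Si](c1ccccc1)(c1ccccc1)C(C)(C)C)[C@@H](C)C(=O)OC(C)(C)C.[K+] | intermediate
37 | ring-expanded enone: 6-methyl-6-(triethylsilyloxy)cyclohex-2-enone (C12=O, C13=C14, 11α-OTES) with the C2 and C9 chains unchanged | CC[Si](CC)(CC)O[C@H]([C@H]1[C@](C)(O[Si](CC)(CC)CC)C(=O)C=C[C@]1(C)[C@H](O[Si](CC)(CC)CC)CC/C(C)=C\I)[C@@](O[Si](CC)(CC)CC)(CO[Si](c1ccccc1)(c1ccccc1)C(C)(C)C)[C@@H](C)C(=O)OC(C)(C)C | intermediate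
38 | 12α-allylic alcohol of 37 | CC[Si](CC)(CC)O[C@H]([C@H]1[C@](C)(O[Si](CC)(CC)CC)[C@H](O)C=C[C@]1(C)[C@H](O[Si](CC)(CC)CC)CC/C(C)=C\I)[C@@](O[Si](CC)(CC)CC)(CO[Si](c1ccccc1)(c1ccccc1)C(C)(C)C)[C@@H](C)C(=O)OC(C)(C)C | intermediate
39 | 2,8,9,11,12-pentaol (7-O-TBDPS, tert-butyl ester, vinyl iodide retained) | O[C@H]([C@H]1[C@](C)(O)[C@H](O)C=C[C@]1(C)[C@H](O)CC/C(C)=C\I)[C@@](O)(CO[Si](c1ccccc1)(c1ccccc1)C(C)(C)C)[C@@H](C)C(=O)OC(C)(C)C | intermediate
40 | 2,9,12-triacetate of 39 | CC(=O)O[C@H]([C@H]1[C@](C)(O)[C@H](OC(C)=O)C=C[C@]1(C)[C@H](OC(C)=O)CC/C(C)=C\I)[C@@](O)(CO[Si](c1ccccc1)(c1ccccc1)C(C)(C)C)[C@@H](C)C(=O)OC(C)(C)C | intermediate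
41 | 7-hydroxy triacetate (primary alcohol) | CC(=O)O[C@H]([C@H]1[C@](C)(O)[C@H](OC(C)=O)C=C[C@]1(C)[C@H](OC(C)=O)CC/C(C)=C\I)[C@@](O)(CO)[C@@H](C)C(=O)OC(C)(C)C | intermediate
42 | 7-oxo triacetate (α-hydroxy aldehyde with Z vinyl iodide) | CC(=O)O[C@H]([C@H]1[C@](C)(O)[C@H](OC(C)=O)C=C[C@]1(C)[C@H](OC(C)=O)CC/C(C)=C\I)[C@@](O)(C=O)[C@@H](C)C(=O)OC(C)(C)C | intermediate
43 | bicyclic seco-lactone: 2,9,12-triacetoxy-7,8,11-trihydroxybriara-5(Z),13-diene tert-butyl C19 ester | CC(=O)O[C@@H]1[C@H]2[C@](C)(O)[C@H](OC(C)=O)C=C[C@]2(C)[C@H](OC(C)=O)CC/C(C)=C\[C@H](O)[C@@]1(O)[C@@H](C)C(=O)OC(C)(C)C | intermediate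
44 | CNP0129620.2 | CC(=O)O[C@@H]1[C@H]2[C@](C)(O)[C@H](OC(C)=O)C=C[C@]2(C)[C@H](OC(C)=O)CC/C(C)=C\[C@@H]2OC(=O)[C@H](C)[C@]21O | target

**Step count and risks**

Total: 26 steps. Longest linear sequence: 19 steps (steps 1–9, then 17–26).

Step 19 (key step). What may go wrong: the vinylic ring carbon C13 migrates in place of C10, or the shift runs through a cation-bridged cisoid arrangement and delivers the C11 epimer, or the alkoxide triggers β-elimination in the ester arm. The fallback uses known chemistry and is still a five-to-six ring enlargement. It sets out from 31: Sc(OTf)3-catalysed homologation with diazoethane inserts CH(CH3) between C12 and the more substituted α′-carbon C10 to give the 6-methylcyclohex-2-enone F1 (C11 epimers). KHMDS followed by 2-(phenylsulfonyl)-3-phenyloxaziridine should hydroxylate the cross-conjugated enolate on the α face, anti to the C9 chain, to the 11-hydroxy enone F2. TESOTf/2,6-lutidine silylates F2 and the route is rejoined at 37.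

Step 17. What may go wrong: poor facial selectivity on the aldehyde, because the intrinsic dipole-controlled bias of the α-silyloxy aldehyde opposes the anti chair transition state, so the C9 epimer or the syn aldol may dominate. The fallback replaces the closed lithium transition state by a chelation-controlled open one. It sets out from 16 and 28: 16 is converted with LDA/TMSCl into the 2-silyloxycyclopentadiene F3, and 28 is desilylated with HF·pyridine to the α-hydroxy aldehyde F4. A MgBr2·OEt2-mediated Mukaiyama aldol, in which magnesium bridges the aldehyde and the free C8 hydroxyl and the diene attacks past the small CH2OTBDPS arm and anti to the C2 chain, should give the aldol diol F5. Bis-silylation with TESOTf/2,6-lutidine comes back to the route at 31.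

Step 25. What may go wrong: poor facial selectivity at C7 during ring closure (or slow closure of the strained ten-membered ring with competing reduction of the iodide). The fallback changes the lactonisation from retentive to invertive. It sets out from 42: if the ring closure gives mainly the 7-epimeric carbinol F6, TFA cleaves its tert-butyl ester to the hydroxy acid F7, and Mitsunobu lactonisation (PPh3, DIAD) closes the γ-lactone with inversion at C7, coming back to the route at 44.

**Further compounds**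

F1 | step 19 | 6-methylcyclohex-2-enone from diazoethane ring expansion of 31 (C11-H, both epimers) | CC[Si](CC)(CC)O[C@H]([C@H]1C(C)C(=O)C=C[C@]1(C)[C@H](O[Si](CC)(CC)CC)CC/C(C)=C\I)[C@@](O[Si](CC)(CC)CC)(CO[Si](c1ccccc1)(c1ccccc1)C(C)(C)C)[C@@H](C)C(=O)OC(C)(C)C
F2 | step 19 | 11α-hydroxy-11β-methyl cyclohex-2-enone (free tertiary alcohol of 37) | CC[Si](CC)(CC)O[C@H]([C@H]1[C@](C)(O)C(=O)C=C[C@]1(C)[C@H](O[Si](CC)(CC)CC)CC/C(C)=C\I)[C@@](O[Si](CC)(CC)CC)(CO[Si](c1ccccc1)(c1ccccc1)C(C)(C)C)[C@@H](C)C(=O)OC(C)(C)C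
F3 | step 17 | 2-(trimethylsilyloxy)cyclopenta-1,3-diene derived from 16 | C[Si](C)(C)OC1=C[C@](C)(C=C1)[C@H](O[Si](CC)(CC)CC)CC/C(C)=C\I
F4 | step 17 | tert-butyl (2R,3S)-4-[(tert-butyldiphenylsilyl)oxy]-3-formyl-3-hydroxy-2-methylbutanoate | CC(C)(C)OC(=O)[C@H](C)[C@](O)(CO[Si](c1ccccc1)(c1ccccc1)C(C)(C)C)C=O
F5 | step 17 | aldol diol (8-OH, 9-OH free; otherwise as 31) | O[C@H]([C@H]1C(=O)C=C[C@]1(C)[C@H](O[Si](CC)(CC)CC)CC/C(C)=C\I)[C@@](O)(CO[Si](c1ccccc1)(c1ccccc1)C(C)(C)C)[C@@H](C)C(=O)OC(C)(C)C
F6 | step 25 | 7-epimer of 43 | CC(=O)O[C@@H]1[C@H]2[C@](C)(O)[C@H](OC(C)=O)C=C[C@]2(C)[C@H](OC(C)=O)CC/C(C)=C\[C@@H](O)[C@@]1(O)[C@@H](C)C(=O)OC(C)(C)C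
F7 | step 25 | 7-epi seco acid (C19 carboxylic acid of F6) | CC(=O)O[C@@H]1[C@H]2[C@](C)(O)[C@H](OC(C)=O)C=C[C@]2(C)[C@H](OC(C)=O)CC/C(C)=C\[C@@H](O)[C@@]1(O)[C@@H](C)C(=O)O
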